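**Retrosynthetic overview**
1. Target ⇐ dehydration of a tertiary 3a‑hydroxy γ‑lactone whose 6‑OH already carries the palmitate (only the butenolide C=C can form).
2. Hydroxy lactone ⇐ a cis‑epoxy acid; the carboxyl opens the oxirane at the methyl‑bearing carbon with inversion, which puts the lactone oxygen trans to the 6‑oxygen (7aR).
3. cis‑Epoxide ⇐ hydroxyl‑directed epoxidation of a (4‑hydroxy‑2,6,6‑trimethylcyclohexenyl)acetate; the alkene ⇐ dehydration of a β‑hydroxy ester.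
4. β‑Hydroxy ester ⇐ intermolecular aldol addition of the lithium enolate of ethyl acetate to silylated (4R,6R)‑4‑hydroxy‑2,2,6‑trimethylcyclohexanone (forms the C3–C3a bond).
5. That ketone ⇐ ketoisophorone; the carbocycle is bought, and the lactone ring is the only ring made (step 8).

Assumption: reagents, bases, catalysts and solvents are not numbered; numbers go to substrates, the two added carbon fragments (ethyl acetate, palmitoyl chloride) and in‑flask intermediates. Compounds 2–8 use cyclohexanone numbering (C1 = hindered C=O, C2 = CMe2, C4 = carbinol carbon, C6 = CHMe).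

**Step 1**
Reactants: 1 ketoisophorone (2,6,6‑trimethylcyclohex‑2‑ene‑1,4‑dione)
Product: 2 (6R)‑2,2,6‑trimethylcyclohexane‑1,4‑dione
Conditions: baker's yeast (Saccharomyces cerevisiae), sucrose, H2O, 30 °C, slow feed of 1; recrystallise
Reagents that add atoms: none
Why: Enzymatic conjugate reduction by the yeast ene‑reductases adds H2 only across the enedione C=C and sets the methyl‑bearing centre as R; crystallisation upgrades the ee.

**Step 2**
Reactants: 2 (6R)‑2,2,6‑trimethylcyclohexane‑1,4‑dione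
Product: 3 (4R,6R)‑4‑hydroxy‑2,2,6‑trimethylcyclohexan‑1‑one
Conditions: LiBH(s‑Bu)3 (1.05 equiv), THF, −78 °C; then NaOH, H2O2, 0 °C; recrystallise
Reagents that add atoms: none
Why: Chemo‑ and diastereoselective ketone reduction: the C1 carbonyl (between CMe2 and CHMe) is shielded, and the bulky hydride attacks the C4 carbonyl equatorially because the axial path is blocked by the syn‑axial C2 methyl (as in 3,3,5‑trimethylcyclohexanone), giving the axial OH trans to the C6 methyl (4R).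

**Step 3**
Reactants: 3 (4R,6R)‑4‑hydroxy‑2,2,6‑trimethylcyclohexan‑1‑one
Product: 4 (4R,6R)‑4‑[(tert‑butyldimethylsilyl)oxy]‑2,2,6‑trimethylcyclohexan‑1‑one
Conditions: TBSCl, imidazole, DMF, rt
Reagents that add atoms: tert‑butyldimethylsilyl chloride, CC(C)(C)[Si](C)(C)Cl
Why: Standard imidazole‑promoted silylation of a secondary alcohol; the hindered ketone is untouched and no stereocentre changes.

**Step 4**
Reactants: 4 (4R,6R)‑4‑[(tert‑butyldimethylsilyl)oxy]‑2,2,6‑trimethylcyclohexan‑1‑one; 5 ethyl acetate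
Product: 7 ethyl 2‑[(1S,4R,6R)‑4‑[(tert‑butyldimethylsilyl)oxy]‑1‑hydroxy‑2,2,6‑trimethylcyclohexyl]acetate, via lithium enolate 6 (not isolated)
Conditions: LiN(i‑Pr)2 (commercial solution, 1.5 equiv), THF, −78 °C, add 5, 30 min; then 4, −78 °C, 3 h; AcOH quench at −78 °C
Reagents that add atoms: none
Why: Intermolecular aldol addition of a small, reactive ester enolate to the ketone; axial attack (the equatorial path is blocked by the axial C2 methyl) is expected to give the 1S carbinol, but C1 becomes sp2 in step 5, so either epimer serves.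

**Step 5**
Reactants: 7 ethyl 2‑[(1S,4R,6R)‑4‑[(tert‑butyldimethylsilyl)oxy]‑1‑hydroxy‑2,2,6‑trimethylcyclohexyl]acetate
Product: 9 ethyl 2‑[(4R)‑4‑[(tert‑butyldimethylsilyl)oxy]‑2,6,6‑trimethylcyclohex‑1‑en‑1‑yl]acetate, via exocyclic enoate 8 (not isolated)
Conditions: SOCl2, pyridine, CH2Cl2, 0 °C; crude, then NaOEt (0.3 equiv), EtOH, 50 °C
Reagents that add atoms: none
Why: Chlorosulfite dehydration gives mainly the conjugated enoate 8 (1‑OH and 6‑H are cis, so no ring hydrogen is anti‑periplanar). Alkoxide equilibration (Kon–Linstead deconjugation) then moves the double bond into the ring to the tetrasubstituted, strain‑relieved β,γ‑isomer; only C6 has a γ‑hydrogen, so one endocyclic isomer is possible.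

**Step 6**
Reactants: 9 ethyl 2‑[(4R)‑4‑[(tert‑butyldimethylsilyl)oxy]‑2,6,6‑trimethylcyclohex‑1‑en‑1‑yl]acetate
Product: 10 ethyl 2‑[(4R)‑4‑hydroxy‑2,6,6‑trimethylcyclohex‑1‑en‑1‑yl]acetate
Conditions: Bu4NF, AcOH (1:1), THF, rt
Reagents that add atoms: none
Why: Fluoride desilylation; the acetic acid buffer prevents base‑induced reconjugation, and the carbinol centre is untouched.

**Step 7**
Reactants: 10 ethyl 2‑[(4R)‑4‑hydroxy‑2,6,6‑trimethylcyclohex‑1‑en‑1‑yl]acetate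
Product: 11 ethyl 2‑[(1R,4S,6S)‑4‑hydroxy‑2,2,6‑trimethyl‑7‑oxabicyclo[4.1.0]heptan‑1‑yl]acetate (oxirane oxygen cis to the OH)
Conditions: VO(acac)2 (5 mol %), t‑BuOOH (1.5 equiv, in decane), toluene, 0 °C to rt
Reagents that add atoms: tert‑butyl hydroperoxide, CC(C)(C)OO
Why: Hydroxyl‑directed (Sharpless–Michaelson) vanadium‑catalysed epoxidation: the homoallylic vanadate delivers the peroxide oxygen to the face carrying the OH, setting both oxirane carbons cis to it.

**Step 8**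
Reactants: 11 ethyl 2‑[(1R,4S,6S)‑4‑hydroxy‑2,2,6‑trimethyl‑7‑oxabicyclo[4.1.0]heptan‑1‑yl]acetate
Product: 13 (3aR,6S,7aR)‑3a,6‑dihydroxy‑4,4,7a‑trimethylhexahydro‑1‑benzofuran‑2(3H)‑one, via epoxy acid 12 (not isolated)
Conditions: LiOH, THF/H2O, rt; then 1 M HCl to pH 3, EtOAc, rt
Reagents that add atoms: lithium hydroxide, [Li+].[OH-]
Why: Saponification, then acid‑promoted epoxide‑opening lactonisation: the carboxyl group sits on the face opposite the oxirane oxygen and attacks the methyl‑bearing carbon with inversion, giving the cis‑fused γ‑lactone with its ring oxygen trans to the 6‑OH (7aR) and a tertiary 3a‑OH.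

**Step 9**
Reactants: 13 (3aR,6S,7aR)‑3a,6‑dihydroxy‑4,4,7a‑trimethylhexahydro‑1‑benzofuran‑2(3H)‑one; 14 palmitoyl chloride (hexadecanoyl chloride)
Product: 15 (3aR,6S,7aR)‑3a‑hydroxy‑4,4,7a‑trimethyl‑2‑oxooctahydro‑1‑benzofuran‑6‑yl hexadecanoate
Conditions: pyridine, 4‑(dimethylamino)pyridine (cat.), CH2Cl2, 0 °C to rt
Reagents that add atoms: none
Why: Nucleophile‑catalysed acylation is selective for the secondary alcohol; the tertiary 3a‑OH between two quaternary carbons does not react, and C6 keeps its configuration.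

**Step 10**
Reactants: 15 (3aR,6S,7aR)‑3a‑hydroxy‑4,4,7a‑trimethyl‑2‑oxooctahydro‑1‑benzofuran‑6‑yl hexadecanoate
Product: 16 (−)‑3‑O‑palmitoylloliolide, (6S,7aR)‑4,4,7a‑trimethyl‑2‑oxo‑2,4,5,6,7,7a‑hexahydro‑1‑benzofuran‑6‑yl hexadecanoate
Conditions: SOCl2, pyridine, 0 °C to rt
Reagents that add atoms: none
Why: Chlorosulfite dehydration of the β‑hydroxy lactone; C4 and C7a are quaternary, so the only β‑hydrogens are on the lactone CH2 and only the butenolide can form, with no stereocentre touched.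

**Compound list**
1 | 2,6,6‑trimethylcyclohex‑2‑ene‑1,4‑dione (ketoisophorone) | CC1=CC(=O)CC(C)(C)C1=O | starting material
2 | (6R)‑2,2,6‑trimethylcyclohexane‑1,4‑dione | C[C@@H]1CC(=O)CC(C)(C)C1=O | intermediate
3 | (4R,6R)‑4‑hydroxy‑2,2,6‑trimethylcyclohexan‑1‑one (OH trans to the C6 methyl) | C[C@@H]1C[C@@H](O)CC(C)(C)C1=O | intermediate
4 | (4R,6R)‑4‑[(tert‑butyldimethylsilyl)oxy]‑2,2,6‑trimethylcyclohexan‑1‑one | C[C@@H]1C[C@@H](O[Si](C)(C)C(C)(C)C)CC(C)(C)C1=O | intermediate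
5 | ethyl acetate | CCOC(C)=O | starting material
6 | lithium enolate of ethyl acetate, LiOC(=CH2)OEt | [Li]OC(=C)OCC | intermediate
7 | ethyl 2‑[(1S,4R,6R)‑4‑[(tert‑butyldimethylsilyl)oxy]‑1‑hydroxy‑2,2,6‑trimethylcyclohexyl]acetate | C[C@@H]1C[C@@H](O[Si](C)(C)C(C)(C)C)CC(C)(C)[C@]1(O)CC(=O)OCC | intermediate
8 | ethyl (2E)‑2‑[(4R,6R)‑4‑[(tert‑butyldimethylsilyl)oxy]‑2,2,6‑trimethylcyclohexylidene]acetate | C[C@@H]1C[C@@H](O[Si](C)(C)C(C)(C)C)CC(C)(C)/C1=C/C(=O)OCC | intermediate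
9 | ethyl 2‑[(4R)‑4‑[(tert‑butyldimethylsilyl)oxy]‑2,6,6‑trimethylcyclohex‑1‑en‑1‑yl]acetate | CC1=C(CC(=O)OCC)C(C)(C)C[C@H](O[Si](C)(C)C(C)(C)C)C1 | intermediate
10 | ethyl 2‑[(4R)‑4‑hydroxy‑2,6,6‑trimethylcyclohex‑1‑en‑1‑yl]acetate | CC1=C(CC(=O)OCC)C(C)(C)C[C@H](O)C1 | intermediate
11 | ethyl 2‑[(1R,4S,6S)‑4‑hydroxy‑2,2,6‑trimethyl‑7‑oxabicyclo[4.1.0]heptan‑1‑yl]acetate | C[C@]12C[C@@H](O)CC(C)(C)[C@@]1(CC(=O)OCC)O2 | intermediate
12 | 2‑[(1R,4S,6S)‑4‑hydroxy‑2,2,6‑trimethyl‑7‑oxabicyclo[4.1.0]heptan‑1‑yl]acetic acid | C[C@]12C[C@@H](O)CC(C)(C)[C@@]1(CC(=O)O)O2 | intermediate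
13 | (3aR,6S,7aR)‑3a,6‑dihydroxy‑4,4,7a‑trimethylhexahydro‑1‑benzofuran‑2(3H)‑one | O[C@H]1CC(C)(C)[C@]2(O)CC(=O)O[C@]2(C)C1 | intermediate
14 | hexadecanoyl chloride (palmitoyl chloride) | CCCCCCCCCCCCCCCC(=O)Cl | starting material
15 | (3aR,6S,7aR)‑3a‑hydroxy‑4,4,7a‑trimethyl‑2‑oxooctahydro‑1‑benzofuran‑6‑yl hexadecanoate | CCCCCCCCCCCCCCCC(=O)O[C@H]1CC(C)(C)[C@]2(O)CC(=O)O[C@]2(C)C1 | intermediate
16 | (−)‑3‑O‑palmitoylloliolide, (6S,7aR)‑4,4,7a‑trimethyl‑2‑oxo‑2,4,5,6,7,7a‑hexahydro‑1‑benzofuran‑6‑yl hexadecanoate | CCCCCCCCCCCCCCCC(=O)O[C@H]1CC(C)(C)C2=CC(=O)O[C@]2(C)C1 | target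

**Totals**
Total steps: 10. Longest linear sequence: 10 (1 → 16); ethyl acetate 5 and palmitoyl chloride 14 enter as single compounds.

**Three steps most likely to fail, with fallbacks**

Step 4 (aldol addition to a ketone flanked by a quaternary and a tertiary carbon; enolisation or retro‑aldol may limit conversion). The fallback sets out from 4 and replaces the aldol by a carbonyl allylation. CH2=CHCH2MgBr in THF at 0 °C adds through a cyclic transition state even to very hindered ketones and gives (1S,4R,6R)‑4‑[(tert‑butyldimethylsilyl)oxy]‑2,2,6‑trimethyl‑1‑(prop‑2‑en‑1‑yl)cyclohexan‑1‑ol F1. Ozonolysis (O3, CH2Cl2, −78 °C, then Me2S) gives 2‑[(1S,4R,6R)‑4‑[(tert‑butyldimethylsilyl)oxy]‑1‑hydroxy‑2,2,6‑trimethylcyclohexyl]acetaldehyde F2. Pinnick oxidation (NaClO2, NaH2PO4, 2‑methylbut‑2‑ene, t‑BuOH/H2O) gives 2‑[(1S,4R,6R)‑4‑[(tert‑butyldimethylsilyl)oxy]‑1‑hydroxy‑2,2,6‑trimethylcyclohexyl]acetic acid F3. Alkylation with EtI and K2CO3 in DMF comes back to the route at 7.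

Step 5 (regiochemistry of the dehydration; the equilibration may stop short of complete deconjugation). The fallback sets out from 4 and fixes the double bond before the side chain is attached. KN(SiMe3)2 and PhNTf2 in THF at −78 °C give (4R)‑4‑[(tert‑butyldimethylsilyl)oxy]‑2,6,6‑trimethylcyclohex‑1‑en‑1‑yl trifluoromethanesulfonate F4; only C6 can enolise, so the alkene position is unambiguous. Negishi‑type coupling with the Reformatsky reagent BrZnCH2CO2Et and Pd(PPh3)4 (zerovalent palladium) in THF at 60 °C comes back to the route at 9.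

Step 7 (the vanadate may react slowly with a tetrasubstituted alkene next to a gem‑dimethyl group, and Lewis‑acidic vanadium may open the oxirane early). The fallback sets out from 10 and switches to an oxidative lactonisation of the free acid. LiOH in THF/H2O gives 2‑[(4R)‑4‑hydroxy‑2,6,6‑trimethylcyclohex‑1‑en‑1‑yl]acetic acid F5. 3‑Chloroperbenzoic acid in CH2Cl2 at 0 °C then epoxidises cis to the OH (Henbest hydrogen‑bond direction, on the face away from the pseudoaxial ring methyl); the epoxy acid 12 lactonises in the flask, and the route is rejoined at 13.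

**Further compounds**
F1 | step 4 | (1S,4R,6R)‑4‑[(tert‑butyldimethylsilyl)oxy]‑2,2,6‑trimethyl‑1‑(prop‑2‑en‑1‑yl)cyclohexan‑1‑ol | C[C@@H]1C[C@@H](O[Si](C)(C)C(C)(C)C)CC(C)(C)[C@]1(O)CC=C
F2 | step 4 | 2‑[(1S,4R,6R)‑4‑[(tert‑butyldimethylsilyl)oxy]‑1‑hydroxy‑2,2,6‑trimethylcyclohexyl]acetaldehyde | C[C@@H]1C[C@@H](O[Si](C)(C)C(C)(C)C)CC(C)(C)[C@]1(O)CC=O
F3 | step 4 | 2‑[(1S,4R,6R)‑4‑[(tert‑butyldimethylsilyl)oxy]‑1‑hydroxy‑2,2,6‑trimethylcyclohexyl]acetic acid | C[C@@H]1C[C@@H](O[Si](C)(C)C(C)(C)C)CC(C)(C)[C@]1(O)CC(=O)O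
F4 | step 5 | (4R)‑4‑[(tert‑butyldimethylsilyl)oxy]‑2,6,6‑trimethylcyclohex‑1‑en‑1‑yl trifluoromethanesulfonate | CC1=C(OS(=O)(=O)C(F)(F)F)C(C)(C)C[C@H](O[Si](C)(C)C(C)(C)C)C1
F5 | step 7 | 2‑[(4R)‑4‑hydroxy‑2,6,6‑trimethylcyclohex‑1‑en‑1‑yl]acetic acid | CC1=C(CC(=O)O)C(C)(C)C[C@H](O)C1
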